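## The problem

Compound 18 is an open-chain mono-ester of a 1,3-diol. A five-carbon chain carries a 3,4-dimethoxyphenyl carbinol at C1 (S), a tertiary carbon C2 (R) with an acyloxymethyl arm, and an (E)-4-methoxystyryl unit at C4–C5. The acyl group is (Z)-2-(hydroxymethyl)but-2-enoyl, with the C4' methyl cis to the ester carbonyl. No ring has to be made, so the work lies in joining three chain pieces at C2 (aryl carbonyl carbon, cinnamyl unit, one-carbon oxygenated arm) and in setting two adjacent stereocentres.

The two centres can steer each other. A C2 centre can direct hydride to a C1 ketone through a chelate with the hydroxymethyl oxygen, and a C1 carbinol could direct bond formation at C2. Only one centre therefore needs an external source of asymmetry.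

Several groups are fragile:
- The benzylic alcohol on the electron-rich ring ionises under acid.
- The 4-methoxystyrene rules out hydrogenolysis, ozonolysis and unselective hydroboration.
- The Z enoate drifts to the E isomer whenever its acyl carbon is activated in the presence of nucleophilic catalysts.
- The 1,3-hydroxy ester can shift its acyl group under base.

Three hydroxyls (primary on the core, secondary benzylic, primary allylic on the side chain) must also be told apart. The enabling feature is that C2 bears a CH2–O arm and sits next to the aryl-bearing C1. With C1 at the ketone level, C2 is the α-carbon of an aryl alkyl ketone, and its enol silane of single geometry can take up formaldehyde under a chiral Lewis acid.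

## Retrosynthesis

**Side-chain O–Si bond and ester CH2–O bond.** Target 18 is traced to its silyl ether 17, and 17 is cut between the primary carbinol carbon and the carboxylate oxygen into diol 10 and acid 16. The alkyl–oxygen cut is preferred to the usual acyl–oxygen cut for two reasons. Activating the acyl carbon of a Z-2-substituted but-2-enoic acid invites Z to E isomerisation. Activating the alcohol (Mitsunobu) separates the primary from the hindered benzylic hydroxyl more sharply and leaves the acid as a passive carboxylate. The precursors are a two-stereocentre diol and a four-carbon acid. The forward reaction must be regioselective for the primary hydroxyl, and the final desilylation must be buffered.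

**C1–H bond.** Diol 10 is traced to β-hydroxy ketone 9. Raising C1 to the ketone removes one stereocentre and turns C2 into an enolisable α-carbon, which is what the next cut needs. The neighbouring cut of the aryl–C1 bond would demand an α-branched aldehyde that epimerises more easily and offers weaker 1,2-induction. The forward reduction must deliver hydride within a chelate between the carbonyl and the free hydroxyl, anti to the cinnamyl branch.

**C2–CH2OH bond (key).** Ketone 9 is cut into enol silane 7 and formaldehyde 8. Cutting the C2–C3 bond instead would require asymmetric allylation of a β-oxygenated enolate, which tends to expel the β-oxygen. Bringing the one-carbon unit last avoids this and uses the cheapest electrophile. The precursor 7 has no stereocentre. The forward reaction must choose one face of the enol double bond, which requires a single enol geometry.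

**O–Si bond and C2–C3 bond.** Enol silane 7 comes from ketone 5 through its lithium Z enolate 6. Ketone 5 is cut at C2–C3 into acetophenone 3 (as its lithium enolate 4) and cinnamyl bromide 2, made from alcohol 1. Aryl alkyl ketones enolise to the Z enolate with high preference, so the geometry needed by the key step is delivered by the substrate class. The forward alkylation must stop after one alkyl group.

**Carboxyl C–C bond of the acid.** Acid 16 is cut at the vinyl–CO2H bond to vinyllithium 15, made from vinyl iodide 14. Iodide 14 is the silyl ether of iodo alcohol 13, which comes from iodo enal 12 and crotonaldehyde 11. The olefin geometry is fixed at the α-iodination, where the methyl ends up cis to iodine and trans to the formyl group. Exchanging iodine for carboxyl with retention then places methyl cis to the carboxyl, which is the Z acid. Condensation routes to 2-(hydroxymethyl)but-2-enoates normally give the E isomer, which is why this cut is preferred.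

## Roads not taken

**Alternative 1:** The cut is at the C3–C4 single bond, with C2–H formed in the same operation. 9-Borabicyclo[3.3.1]nonane would add to the 1,1-disubstituted alkene of the bis-silylated methylene diol A2. The resulting B-alkyl borane would be coupled in the same pot with bromostyrene A3 under PdCl2(dppf) (Suzuki–Miyaura) to give A1, whose double desilylation leads to diol 10.
- Merits: the route is convergent, the styrene geometry is bought with A3, and no enolisable α-stereocentre ketone is ever present. It is better than the chosen plan in configurational safety of C2.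
- Weak points: C2 is set by acyclic 1,2-induction from C1 in a hydroboration where aryl and silyloxy compete as the directing substituents. A2 must first be obtained as one enantiomer, and Morita–Baylis–Hillman reactions of electron-rich benzaldehydes are slow and hard to render asymmetric. Ester reduction, double silylation and double desilylation add steps.
- Comparison: the chosen plan sets against it a catalytic enantioselective step on the substrate class for which it was developed, and a shorter path to 10.

**Alternative 2:** The cut is at the C2'–CH2OH bond of the side chain, with C3'–H formed at the same time. i-Bu2AlH modified by HMPA or N-methylmorpholine N-oxide would add H and Al cis across the triple bond of ynoate A5. The α-alumino acrylate would be trapped by formaldehyde 8 to give A4, the benzylic triethylsilyl ether of the target.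
- Merits: the Z geometry follows from syn addition, and the acid fragment shrinks to commercial but-2-ynoic acid A6. In step economy of the side chain this road is better than the chosen four-step acid synthesis.
- Weak points: an aluminium hydride meets the fully assembled ester at the penultimate step, where 1,2-reduction would cut the molecule in two. The vinylaluminium can lose its geometry through an allenolate on warming, and monomeric formaldehyde and HMPA are awkward. The benzylic hydroxyl still needs a silyl group on and off, and the road says nothing about the two core stereocentres.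
- Comparison: the chosen plan sets against it an olefin geometry locked early in a small vinyl iodide, so the geometric risk is taken on cheap material.

**Alternative 3:** The cut is at C1–H, with both stereocentres fixed in one reduction. An NADPH-dependent ketoreductase would reduce one of the rapidly interconverting enantiomers of racemic keto ester A8 to hydroxy ester A7. Hydride reduction of the ester would then give diol 10.
- Merits: both centres come from one mild step, and the β-keto ester precursor monoalkylates cleanly, which removes the over-alkylation problem of the chosen route. It is also one step shorter to 10, so it is better in step count and in the alkylation.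
- Weak points: the enzyme must accept a bulky, lipophilic substrate with two aryl groups and an electron-rich, poorly electrophilic ketone. It must also give the one needed diastereomer out of four, which cannot be predicted from structure and needs panel screening.
- Comparison: the chosen plan sets against it two stereocontrol events with known models. These are the ligand-controlled face selection on a Z aryl ketone enol silane and the chelation-controlled hydride delivery, and each can be tuned separately.

Key step: step 4

Assumption: the sense of induction of the scandium–bipyridine catalyst on 7 is taken to follow that of simpler Z aryl ketone enol silanes. The ligand is written as its (R,R) antipode and is exchanged for (S,S) if correlation of 10 shows the opposite sense.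

## Route

Step 1
Reactants: 1 (E)-3-(4-methoxyphenyl)prop-2-en-1-ol
Product: 2 (E)-1-(3-bromoprop-1-en-1-yl)-4-methoxybenzene
Conditions: PBr3 (0.4 equiv), Et2O, −10 → 0 °C; cold NaHCO3 wash, used at once as a solution
Reagents that add atoms: phosphorus tribromide, BrP(Br)Br
Why: Bromination of a primary allylic alcohol through its phosphite ester; the conjugated E alkene is kept and the labile bromide is not stored or chromatographed.

Step 2
Reactants: 3 1-(3,4-dimethoxyphenyl)ethan-1-one; 2 (E)-1-(3-bromoprop-1-en-1-yl)-4-methoxybenzene
Product: 5 (E)-1-(3,4-dimethoxyphenyl)-5-(4-methoxyphenyl)pent-4-en-1-one, via lithium enolate 4 (not isolated)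
Conditions: LiN(i-Pr)2 (1.5 equiv), 3 (1.5 equiv), THF, −78 °C; then 2 (1.0 equiv), −78 → −20 °C
Reagents that add atoms: none
Why: Enolate alkylation (SN2 at the primary allylic carbon) of a preformed lithium enolate; the excess of cheap enolate and the low temperature should keep proton exchange with the product, and hence double alkylation, low.

Step 3
Reactants: 5 (E)-1-(3,4-dimethoxyphenyl)-5-(4-methoxyphenyl)pent-4-en-1-one
Product: 7 {[(1Z,4E)-1-(3,4-dimethoxyphenyl)-5-(4-methoxyphenyl)penta-1,4-dien-1-yl]oxy}trimethylsilane, via lithium Z-enolate 6 (not isolated)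
Conditions: LiN(SiMe3)2 (1.1 equiv), THF, −78 °C; Me3SiCl (1.3 equiv), −78 → 0 °C; pentane extraction, filtration through Et3N-deactivated silica
Reagents that add atoms: chlorotrimethylsilane, C[Si](C)(C)Cl
Why: Enolisation and O-silylation; aryl alkyl ketones give the Z enolate because the E enolate suffers allylic 1,3-strain between the aryl ring and the C3 methylene, and the only acidic site is the CH2 next to the carbonyl.

Step 4
Reactants: 7 {[(1Z,4E)-1-(3,4-dimethoxyphenyl)-5-(4-methoxyphenyl)penta-1,4-dien-1-yl]oxy}trimethylsilane; 8 formaldehyde (37% aqueous solution)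
Product: 9 (2R,4E)-1-(3,4-dimethoxyphenyl)-2-(hydroxymethyl)-5-(4-methoxyphenyl)pent-4-en-1-one
Conditions: Sc(OTf)3 (10 mol%), (R,R)-6,6'-bis(1-hydroxy-2,2-dimethylpropyl)-2,2'-bipyridine (12 mol%), 37% aq. HCHO (5 equiv), 1,2-dimethoxyethane–H2O 9:1, −20 °C
Reagents that add atoms: none
Why: This is a Mukaiyama aldol addition in aqueous medium, and the closest known reaction type is the scandium-catalysed asymmetric hydroxymethylation of silicon enolates with aqueous formaldehyde. Sc(OTf)3 and the tetradentate bipyridine diol form a water-stable cationic trivalent scandium complex that binds and activates formaldehyde 8 in its chiral pocket. The enol silane 7 attacks through an open transition state and the silyl group is then lost to water, which forms the C2–CH2OH bond. No ring is closed. The one new stereocentre at C2 is controlled by the ligand: formaldehyde has no faces, so selectivity depends only on which face of the enol double bond meets the bound aldehyde, and this is well defined only for a single enol geometry, which the Z configuration of 7 provides. The step needs C-hydroxymethylation to outrun protodesilylation of 7 and needs one addition only; the electron-rich aryl group raises the nucleophilicity of the enol silane, and the product α-carbon is tertiary and no longer silylated, so it should not react again. The isolated styrene and the aryl methyl ethers should be inert to this mild Lewis acid at −20 °C. Ketone 9 is kept cold and near neutral and is reduced promptly, because enolisation would erase C2 and dehydration would give the enone.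

Step 5
Reactants: 9 (2R,4E)-1-(3,4-dimethoxyphenyl)-2-(hydroxymethyl)-5-(4-methoxyphenyl)pent-4-en-1-one
Product: 10 (1S,2R,4E)-1-(3,4-dimethoxyphenyl)-2-(hydroxymethyl)-5-(4-methoxyphenyl)pent-4-en-1-ol
Conditions: Zn(BH4)2 (1.5 equiv), Et2O, −20 → 0 °C; H2O quench
Reagents that add atoms: none
Why: Chelation-controlled ketone reduction; zinc ties the carbonyl and the hydroxyl oxygen into a six-membered chelate and hydride enters anti to the cinnamyl branch at C2, which should set C1 as S (C1–OH syn to the C2 branch along the Ar–C1–C2–CH2O chain), and the near-neutral reagent should not enolise C2 or touch the styrene at this temperature.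

Step 6
Reactants: 11 (E)-but-2-enal
Product: 12 (Z)-2-iodobut-2-enal
Conditions: I2 (1.5 equiv), K2CO3 (1.2 equiv), DMAP (0.2 equiv), THF–H2O 1:1, rt
Reagents that add atoms: iodine, II
Why: α-Iodination of an enal by a Baylis–Hillman-type sequence (conjugate addition of DMAP, iodination of the enolate, elimination of DMAP); elimination gives the more stable isomer with methyl trans to the formyl group, hence cis to iodine (Z).

Step 7
Reactants: 12 (Z)-2-iodobut-2-enal
Product: 13 (Z)-2-iodobut-2-en-1-ol
Conditions: NaBH4 (1.0 equiv), THF–H2O, 0 °C
Reagents that add atoms: none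
Why: 1,2-Reduction of an α-substituted enal by borohydride; the α-iodine hinders conjugate attack and the alkene geometry is not affected.

Step 8
Reactants: 13 (Z)-2-iodobut-2-en-1-ol
Product: 14 tert-butyl{[(Z)-2-iodobut-2-en-1-yl]oxy}dimethylsilane
Conditions: t-BuMe2SiCl (1.1 equiv), imidazole (1.5 equiv), CH2Cl2, 0 °C → rt
Reagents that add atoms: tert-butylchlorodimethylsilane, CC(C)(C)[Si](C)(C)Cl
Why: Standard silylation of a primary alcohol; the silyl ether withstands the organolithium step and the Mitsunobu step and is later removed by fluoride without acid.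

Step 9
Reactants: 14 tert-butyl{[(Z)-2-iodobut-2-en-1-yl]oxy}dimethylsilane
Product: 16 (Z)-2-{[(tert-butyldimethylsilyl)oxy]methyl}but-2-enoic acid, via (E)-vinyllithium 15 (not isolated)
Conditions: t-BuLi (2.1 equiv), Et2O, −78 °C, 15 min; CO2 (g), −78 → −20 °C; 0.5 M aq. HCl to pH 3, 0 °C
Reagents that add atoms: carbon dioxide, O=C=O
Why: Iodine–lithium exchange followed by carboxylation; alkenyllithiums keep their geometry at −78 °C and are carboxylated with retention, so methyl stays cis to the new carboxyl (the E label of 15 and the Z label of 16 differ only through substituent priorities).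

Step 10
Reactants: 10 (1S,2R,4E)-1-(3,4-dimethoxyphenyl)-2-(hydroxymethyl)-5-(4-methoxyphenyl)pent-4-en-1-ol; 16 (Z)-2-{[(tert-butyldimethylsilyl)oxy]methyl}but-2-enoic acid
Product: 17 (2R,4E)-2-[(S)-(3,4-dimethoxyphenyl)(hydroxy)methyl]-5-(4-methoxyphenyl)pent-4-en-1-yl (2Z)-2-{[(tert-butyldimethylsilyl)oxy]methyl}but-2-enoate
Conditions: PPh3 (1.2 equiv), diisopropyl azodicarboxylate (1.2 equiv, added last), 16 (1.1 equiv), THF, 0 °C
Reagents that add atoms: none
Why: Mitsunobu esterification; the phosphonium activates the unhindered primary hydroxyl in preference to the branched benzylic one, and the acid reacts only as a carboxylate nucleophile at the achiral CH2, so no acyl activation occurs that could isomerise the Z enoate and no stereocentre is touched.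

Step 11
Reactants: 17 (2R,4E)-2-[(S)-(3,4-dimethoxyphenyl)(hydroxy)methyl]-5-(4-methoxyphenyl)pent-4-en-1-yl (2Z)-2-{[(tert-butyldimethylsilyl)oxy]methyl}but-2-enoate
Product: 18 (2R,4E)-2-[(S)-(3,4-dimethoxyphenyl)(hydroxy)methyl]-5-(4-methoxyphenyl)pent-4-en-1-yl (2Z)-2-(hydroxymethyl)but-2-enoate
Conditions: Bu4NF (1.5 equiv), AcOH (1.5 equiv), THF, 0 °C → rt
Reagents that add atoms: none
Why: Fluoride cleavage of a primary silyl ether; buffering with acetic acid keeps the medium from becoming basic enough for acyl migration to the benzylic hydroxyl and avoids the acid that would ionise the benzylic alcohol.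

## Compound list

1 | (E)-3-(4-methoxyphenyl)prop-2-en-1-ol | OC/C=C/c1ccc(OC)cc1 | starting material
2 | (E)-1-(3-bromoprop-1-en-1-yl)-4-methoxybenzene | BrC/C=C/c1ccc(OC)cc1 | intermediate
3 | 1-(3,4-dimethoxyphenyl)ethan-1-one | CC(=O)c1ccc(OC)c(OC)c1 | starting material
4 | lithium 1-(3,4-dimethoxyphenyl)ethen-1-olate | [Li]OC(=C)c1ccc(OC)c(OC)c1 | intermediate
5 | (E)-1-(3,4-dimethoxyphenyl)-5-(4-methoxyphenyl)pent-4-en-1-one | O=C(CC/C=C/c1ccc(OC)cc1)c1ccc(OC)c(OC)c1 | intermediate
6 | lithium (1Z,4E)-1-(3,4-dimethoxyphenyl)-5-(4-methoxyphenyl)penta-1,4-dien-1-olate | [Li]O/C(=C\C/C=C/c1ccc(OC)cc1)c1ccc(OC)c(OC)c1 | intermediate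
7 | {[(1Z,4E)-1-(3,4-dimethoxyphenyl)-5-(4-methoxyphenyl)penta-1,4-dien-1-yl]oxy}trimethylsilane | C[Si](C)(C)O/C(=C\C/C=C/c1ccc(OC)cc1)c1ccc(OC)c(OC)c1 | intermediate
8 | formaldehyde | C=O | starting material
9 | (2R,4E)-1-(3,4-dimethoxyphenyl)-2-(hydroxymethyl)-5-(4-methoxyphenyl)pent-4-en-1-one | OC[C@@H](C/C=C/c1ccc(OC)cc1)C(=O)c1ccc(OC)c(OC)c1 | intermediate
10 | (1S,2R,4E)-1-(3,4-dimethoxyphenyl)-2-(hydroxymethyl)-5-(4-methoxyphenyl)pent-4-en-1-ol | OC[C@@H](C/C=C/c1ccc(OC)cc1)[C@H](O)c1ccc(OC)c(OC)c1 | intermediate
11 | (E)-but-2-enal (crotonaldehyde) | C/C=C/C=O | starting material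
12 | (Z)-2-iodobut-2-enal | C/C=C(/C=O)I | intermediate
13 | (Z)-2-iodobut-2-en-1-ol | C/C=C(/CO)I | intermediate
14 | tert-butyl{[(Z)-2-iodobut-2-en-1-yl]oxy}dimethylsilane | C/C=C(/CO[Si](C)(C)C(C)(C)C)I | intermediate
15 | {(E)-1-[(tert-butyldimethylsilyloxy)methyl]prop-1-en-1-yl}lithium | C/C=C(/CO[Si](C)(C)C(C)(C)C)[Li] | intermediate
16 | (Z)-2-{[(tert-butyldimethylsilyl)oxy]methyl}but-2-enoic acid | C/C=C(/CO[Si](C)(C)C(C)(C)C)C(=O)O | intermediate
17 | (2R,4E)-2-[(S)-(3,4-dimethoxyphenyl)(hydroxy)methyl]-5-(4-methoxyphenyl)pent-4-en-1-yl (2Z)-2-{[(tert-butyldimethylsilyl)oxy]methyl}but-2-enoate | C/C=C(/CO[Si](C)(C)C(C)(C)C)C(=O)OC[C@@H](C/C=C/c1ccc(OC)cc1)[C@H](O)c1ccc(OC)c(OC)c1 | intermediate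
18 | (2R,4E)-2-[(S)-(3,4-dimethoxyphenyl)(hydroxy)methyl]-5-(4-methoxyphenyl)pent-4-en-1-yl (2Z)-2-(hydroxymethyl)but-2-enoate | C/C=C(/CO)C(=O)OC[C@@H](C/C=C/c1ccc(OC)cc1)[C@H](O)c1ccc(OC)c(OC)c1 | target

## Step count and least certain steps

Total step count: 11. Longest linear sequence: 7 steps (steps 1, 2, 3, 4, 5, 10, 11). The acid branch (steps 6 to 9) joins at step 10.

**Step 4 (key step).** Face selection may be less sharp than for the simple methyl-substituted enol silanes, because the C2 substituent is a longer cinnamylmethyl group and the aryl ring is more electron-rich. Protodesilylation of 7 in the aqueous Lewis-acidic medium may return ketone 5, and the product may enolise or dehydrate on handling.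

The fallback sets out from bromide 2 and returns at diol 10, setting both centres by an auxiliary-controlled aldol. Bromide 2 alkylates the dianion of acetic acid (AcOH, 2 LiN(i-Pr)2, THF) to give (E)-5-(4-methoxyphenyl)pent-4-enoic acid F1. Pivaloyl chloride and Et3N convert it into the mixed anhydride (E)-5-(4-methoxyphenyl)pent-4-enoic 2,2-dimethylpropanoic anhydride F2, which acylates (S)-4-benzyloxazolidin-2-one (LiCl, Et3N) to give (S)-4-benzyl-3-[(E)-5-(4-methoxyphenyl)pent-4-enoyl]oxazolidin-2-one F3. Its Z boron enolate (Bu2BOTf, i-Pr2NEt, CH2Cl2, −78 °C) adds to 3,4-dimethoxybenzaldehyde in an Evans syn aldol to give (S)-4-benzyl-3-{(2S,4E)-2-[(S)-(3,4-dimethoxyphenyl)(hydroxy)methyl]-5-(4-methoxyphenyl)pent-4-enoyl}oxazolidin-2-one F4. LiBH4 in wet Et2O at 0 °C removes the auxiliary reductively and gives 10.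

**Step 2.** Proton exchange between product 5 and unreacted enolate 4 may lead to double alkylation, and the electron-rich cinnamyl bromide 2 may ionise and decompose before it is consumed.

The fallback sets out from alcohol 1 and returns at ketone 5. DMAP-catalysed transesterification of commercial ethyl 3-(3,4-dimethoxyphenyl)-3-oxopropanoate with 1 in hot toluene gives (E)-3-(4-methoxyphenyl)prop-2-en-1-yl 3-(3,4-dimethoxyphenyl)-3-oxopropanoate F5. Pd(PPh3)4 in THF then effects decarboxylative allylation (Tsuji–Trost type), which delivers the linear mono-allylated ketone 5 without any allylic bromide.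

**Step 5.** The electron-rich aryl ketone is a weak acceptor, so reduction may be slow enough for an open-chain pathway to compete with the zinc chelate and lower the facial selectivity. C2 may also epimerise before reduction.

The fallback sets out from 9 and returns at 10, replacing substrate control by catalyst control. Silylation (t-BuMe2SiCl, imidazole) gives (2R,4E)-2-{[(tert-butyldimethylsilyl)oxy]methyl}-1-(3,4-dimethoxyphenyl)-5-(4-methoxyphenyl)pent-4-en-1-one F6. Corey–Bakshi–Shibata reduction follows, using 1-methyl-3,3-diphenyltetrahydro-1H,3H-pyrrolo[1,2-c][1,3,2]oxazaborole of the appropriate handedness and catecholborane in toluene at −78 °C. Catecholborane is chosen so that the styrene is not hydroborated. With the aryl group as the large substituent and the face chosen by the catalyst enantiomer, this should give (1S,2R,4E)-2-{[(tert-butyldimethylsilyl)oxy]methyl}-1-(3,4-dimethoxyphenyl)-5-(4-methoxyphenyl)pent-4-en-1-ol F7. Bu4NF buffered with AcOH then gives 10.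

**Step 9.** The vinyllithium 15 may undergo silyl migration from oxygen to carbon (retro-Brook type), may lose silanolate to form an allene, or may be protonated before carboxylation.

The fallback sets out from iodide 14 and returns at acid 16 without any carbanion. Heck-type methoxycarbonylation (PdCl2(PPh3)2, CO 1 atm, Et3N, MeOH–DMF, 50 °C) gives methyl (Z)-2-{[(tert-butyldimethylsilyl)oxy]methyl}but-2-enoate F8 with retention of geometry. LiOH in THF–H2O at 0 °C to rt then gives 16.

**Step 10.** The phosphonium may also engage the benzylic hydroxyl, or the 1,3-diol may form a cyclic phosphorane. Either would lead to ester formation at C1, elimination or loss of regioselectivity.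

The fallback sets out from diol 10 and returns at ester 17 by separating activation and substitution. Selective sulfonylation of the primary hydroxyl (TsCl, Et3N, cat. Me3N·HCl, CH2Cl2, 0 °C) gives (2R,4E)-2-[(S)-(3,4-dimethoxyphenyl)(hydroxy)methyl]-5-(4-methoxyphenyl)pent-4-en-1-yl 4-methylbenzenesulfonate F9. The caesium salt of 16 (Cs2CO3, DMF, 50 °C) displaces the sulfonate to give 17.

## Further compounds

F1 | step 4 | (E)-5-(4-methoxyphenyl)pent-4-enoic acid | OC(=O)CC/C=C/c1ccc(OC)cc1
F2 | step 4 | (E)-5-(4-methoxyphenyl)pent-4-enoic 2,2-dimethylpropanoic anhydride | CC(C)(C)C(=O)OC(=O)CC/C=C/c1ccc(OC)cc1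
F3 | step 4 | (S)-4-benzyl-3-[(E)-5-(4-methoxyphenyl)pent-4-enoyl]oxazolidin-2-one | O=C(CC/C=C/c1ccc(OC)cc1)N1[C@@H](Cc2ccccc2)COC1=O
F4 | step 4 | (S)-4-benzyl-3-{(2S,4E)-2-[(S)-(3,4-dimethoxyphenyl)(hydroxy)methyl]-5-(4-methoxyphenyl)pent-4-enoyl}oxazolidin-2-one | O=C([C@@H](C/C=C/c1ccc(OC)cc1)[C@H](O)c1ccc(OC)c(OC)c1)N1[C@@H](Cc2ccccc2)COC1=O
F5 | step 2 | (E)-3-(4-methoxyphenyl)prop-2-en-1-yl 3-(3,4-dimethoxyphenyl)-3-oxopropanoate | O=C(CC(=O)c1ccc(OC)c(OC)c1)OC/C=C/c1ccc(OC)cc1
F6 | step 5 | (2R,4E)-2-{[(tert-butyldimethylsilyl)oxy]methyl}-1-(3,4-dimethoxyphenyl)-5-(4-methoxyphenyl)pent-4-en-1-one | CC(C)(C)[Si](C)(C)OC[C@@H](C/C=C/c1ccc(OC)cc1)C(=O)c1ccc(OC)c(OC)c1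
F7 | step 5 | (1S,2R,4E)-2-{[(tert-butyldimethylsilyl)oxy]methyl}-1-(3,4-dimethoxyphenyl)-5-(4-methoxyphenyl)pent-4-en-1-ol | CC(C)(C)[Si](C)(C)OC[C@@H](C/C=C/c1ccc(OC)cc1)[C@H](O)c1ccc(OC)c(OC)c1
F8 | step 9 | methyl (Z)-2-{[(tert-butyldimethylsilyl)oxy]methyl}but-2-enoate | C/C=C(/CO[Si](C)(C)C(C)(C)C)C(=O)OC
F9 | step 10 | (2R,4E)-2-[(S)-(3,4-dimethoxyphenyl)(hydroxy)methyl]-5-(4-methoxyphenyl)pent-4-en-1-yl 4-methylbenzenesulfonate | Cc1ccc(cc1)S(=O)(=O)OC[C@@H](C/C=C/c1ccc(OC)cc1)[C@H](O)c1ccc(OC)c(OC)c1
A1 | alternative 1 | bis(tert-butyldimethylsilyl) ether of (1S,2R,4E)-1-(3,4-dimethoxyphenyl)-2-(hydroxymethyl)-5-(4-methoxyphenyl)pent-4-en-1-ol | C[Si](C)(C(C)(C)C)OC[C@@H](C/C=C/c1ccc(OC)cc1)[C@H](O[Si](C)(C)C(C)(C)C)c1ccc(OC)c(OC)c1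
A2 | alternative 1 | bis(tert-butyldimethylsilyl) ether of (R)-1-(3,4-dimethoxyphenyl)-2-methylidenepropane-1,3-diol | C=C(CO[Si](C)(C)C(C)(C)C)[C@H](O[Si](C)(C)C(C)(C)C)c1ccc(OC)c(OC)c1
A3 | alternative 1 | (E)-1-(2-bromoethenyl)-4-methoxybenzene | Br/C=C/c1ccc(OC)cc1
A4 | alternative 2 | (2R,4E)-2-[(S)-(3,4-dimethoxyphenyl)(triethylsilyloxy)methyl]-5-(4-methoxyphenyl)pent-4-en-1-yl (2Z)-2-(hydroxymethyl)but-2-enoate | C/C=C(/CO)C(=O)OC[C@@H](C/C=C/c1ccc(OC)cc1)[C@H](O[Si](CC)(CC)CC)c1ccc(OC)c(OC)c1
A5 | alternative 2 | (2R,4E)-2-[(S)-(3,4-dimethoxyphenyl)(triethylsilyloxy)methyl]-5-(4-methoxyphenyl)pent-4-en-1-yl but-2-ynoate | CC#CC(=O)OC[C@@H](C/C=C/c1ccc(OC)cc1)[C@H](O[Si](CC)(CC)CC)c1ccc(OC)c(OC)c1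
A6 | alternative 2 | but-2-ynoic acid | CC#CC(=O)O
A7 | alternative 3 | ethyl (2S,4E)-2-[(S)-(3,4-dimethoxyphenyl)(hydroxy)methyl]-5-(4-methoxyphenyl)pent-4-enoate | CCOC(=O)[C@@H](C/C=C/c1ccc(OC)cc1)[C@H](O)c1ccc(OC)c(OC)c1
A8 | alternative 3 | racemic ethyl (E)-2-(3,4-dimethoxybenzoyl)-5-(4-methoxyphenyl)pent-4-enoate | CCOC(=O)C(C/C=C/c1ccc(OC)cc1)C(=O)c1ccc(OC)c(OC)c1
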